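**Retrosynthetic overview**
1. Target 16 ⇒ homoallylic alcohol 12: the C2–O bond is made last, by a hydroxyl-tethered hydrosilylation/oxidation of the ring alkene that delivers oxygen cis to the side chain; the phenol is freed in the same flask.
2. 12 ⇒ dihydronaphthalene 7 + enal 11: the key C1–C1' bond comes from an enantioselective photoredox/chromium allylic C–H allylation, in which the allyl–benzyl radical of 7 is captured by chiral chromium and adds to the aldehyde, setting C1 and C1' together.
3. 7 ⇒ dibromide 3 + butadiene by an aryne [4+2]. This is the only ring construction: carbocyclic ring B is built onto ring A (from catechol); phenol ring C is bought as 4-iodophenol.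
4. 11 ⇒ 4-iodophenol + acrolein (silylation, Heck).

Assumption: of the two available enantiomers of the indane-fused bis(oxazoline) ligand, the one that sends the allyl group to the Re face of the aldehyde is used in step 6 (checked on the first run by Mosher ester analysis of 12).

**Step 1**
Reactants: 1 catechol (benzene-1,2-diol)
Product: 2 1,2-dimethoxybenzene
Conditions: MeI (2.5 equiv), K2CO3, acetone, reflux
Reagents that add atoms: iodomethane, CI
Why: Williamson ether synthesis, in which both phenoxides are methylated cleanly by the unhindered electrophile; no stereocenter.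

**Step 2**
Reactants: 2 1,2-dimethoxybenzene
Product: 3 1,2-dibromo-4,5-dimethoxybenzene
Conditions: Br2 (2.1 equiv), CH2Cl2, 0 °C to rt
Reagents that add atoms: bromine, BrBr
Why: Electrophilic aromatic bromination, in which each methoxy group directs para so the two bromines enter at C4 and C5 only.

**Step 3**
Reactants: 3 1,2-dibromo-4,5-dimethoxybenzene; 4 buta-1,3-diene
Product: 7 6,7-dimethoxy-1,4-dihydronaphthalene, via (2-bromo-4,5-dimethoxyphenyl)lithium 5 (not isolated), via 4,5-dimethoxybenzyne 6 (not isolated)
Conditions: n-BuLi (1.1 equiv, slow addition), butadiene in tenfold excess, toluene, −40 °C to rt, sealed vessel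
Reagents that add atoms: none
Why: Lithium–bromine exchange followed by loss of LiBr gives the aryne, which is trapped by s-cis butadiene in an aryne Diels–Alder reaction to form ring B with an isolated alkene and two equivalent benzylic–allylic CH2 groups; no stereocenter.

**Step 4**
Reactants: 8 4-iodophenol
Product: 9 tert-butyl(4-iodophenoxy)dimethylsilane
Conditions: TBSCl, imidazole, DMF, rt
Reagents that add atoms: tert-butyldimethylsilyl chloride, CC(C)(C)[Si](C)(C)Cl
Why: Imidazole-promoted O-silylation masks the acidic, easily oxidised phenol for the photoredox step and is removed by fluoride at the end.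

**Step 5**
Reactants: 9 tert-butyl(4-iodophenoxy)dimethylsilane; 10 acrolein
Product: 11 (2E)-3-[4-(tert-butyldimethylsilyloxy)phenyl]prop-2-enal
Conditions: Pd(OAc)2 (3 mol%), Bu4NCl, NaHCO3, acrolein in threefold excess, DMF, 45 °C
Reagents that add atoms: none
Why: Mizoroki–Heck reaction under ligand-free Jeffery conditions, in which syn insertion and syn β-hydride elimination give the E-enal and the mild bicarbonate base spares the aryl silyl ether.

**Step 6**
Reactants: 7 6,7-dimethoxy-1,4-dihydronaphthalene; 11 (2E)-3-[4-(tert-butyldimethylsilyloxy)phenyl]prop-2-enal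
Product: 12 (1S,2E)-3-[4-(tert-butyldimethylsilyloxy)phenyl]-1-[(1R)-6,7-dimethoxy-1,4-dihydronaphthalen-1-yl]prop-2-en-1-ol
Conditions: CrCl2 (10 mol%), indane-fused bis(oxazoline) ligand (12 mol%), 9-mesityl-10-methylacridinium perchlorate (3 mol%), Mg(ClO4)2 (50 mol%), CH2Cl2, 430 nm LEDs, rt; the dihydronaphthalene is used in threefold excess and the unreacted part is recovered on chromatography
Reagents that add atoms: none
Why: Photoredox/chromium dual-catalytic allylic C–H allylation of an aldehyde (radical–polar crossover variant of the Nozaki–Hiyama–Kishi allylation), a redox-neutral addition in which every atom of both partners ends in 12: the excited acridinium oxidises the dimethoxyarene, loss of a benzylic–allylic proton gives the delocalised allyl–benzyl radical, the chiral divalent chromium complex captures it, and the resulting trivalent allylchromium (metal at C3, styrene-type double bond retained) adds at its benzylic terminus to the Re face of 11 through a chair Zimmerman–Traxler transition state whose ring-locked cis allyl unit places the aryl carbon axial, giving the aryl/hydroxyl syn pair (C1 R, C1' S) while the released proton frees the alcohol and the acridine radical returns chromium to the divalent state.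

**Step 7**
Reactants: 12 (1S,2E)-3-[4-(tert-butyldimethylsilyloxy)phenyl]-1-[(1R)-6,7-dimethoxy-1,4-dihydronaphthalen-1-yl]prop-2-en-1-ol
Product: 16 (1S,2R)-1-[(1S,2E)-1-hydroxy-3-(4-hydroxyphenyl)prop-2-en-1-yl]-6,7-dimethoxy-1,2,3,4-tetrahydronaphthalen-2-ol, via dimethylsilyl ether 13 (not isolated), via cis-fused oxasilolane 14 (not isolated), via aryl silyl ether diol 15 (not isolated)
Conditions: (HMe2Si)2NH, rt, then evaporate; Pt2[(CH2=CHSiMe2)2O]3 (0.5 mol%), toluene (0.02 M), 40 °C; KF, KHCO3, 30% H2O2, THF/MeOH, rt; then TBAF, THF, rt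
Reagents that add atoms: hydrogen peroxide, OO
Why: Tamao intramolecular hydrosilylation followed by Tamao–Fleming oxidation, in which the Si–H tethered to the C1' oxygen adds 5-exo to the cis ring alkene from the face of the side chain (the trans β-aryl styrene could only react by a slower 5-endo mode), stereoretentive C–Si oxidation gives the cis C2 hydroxyl (R) and hence the syn-1,3-diol, and fluoride then frees the phenol.

**Compound list**
1 | catechol (benzene-1,2-diol) | Oc1ccccc1O | starting material
2 | 1,2-dimethoxybenzene | COc1ccccc1OC | intermediate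
3 | 1,2-dibromo-4,5-dimethoxybenzene | COc1cc(Br)c(Br)cc1OC | intermediate
4 | buta-1,3-diene | C=CC=C | starting material
5 | (2-bromo-4,5-dimethoxyphenyl)lithium | COc1cc(Br)c([Li])cc1OC | intermediate
6 | 4,5-dimethoxybenzyne | COC1=CC#CC=C1OC | intermediate
7 | 6,7-dimethoxy-1,4-dihydronaphthalene | COc1cc2c(cc1OC)CC=CC2 | intermediate
8 | 4-iodophenol | Oc1ccc(I)cc1 | starting material
9 | tert-butyl(4-iodophenoxy)dimethylsilane | CC(C)(C)[Si](C)(C)Oc1ccc(I)cc1 | intermediate
10 | acrolein (prop-2-enal) | C=CC=O | starting material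
11 | (2E)-3-[4-(tert-butyldimethylsilyloxy)phenyl]prop-2-enal | O=C/C=C/c1ccc(O[Si](C)(C)C(C)(C)C)cc1 | intermediate
12 | (1S,2E)-3-[4-(tert-butyldimethylsilyloxy)phenyl]-1-[(1R)-6,7-dimethoxy-1,4-dihydronaphthalen-1-yl]prop-2-en-1-ol | COc1cc2c(cc1OC)[C@H]([C@@H](O)/C=C/c1ccc(O[Si](C)(C)C(C)(C)C)cc1)C=CC2 | intermediate
13 | O-dimethylsilyl (Si–H) ether of 12, configuration unchanged | COc1cc2c(cc1OC)[C@H]([C@@H](O[SiH](C)C)/C=C/c1ccc(O[Si](C)(C)C(C)(C)C)cc1)C=CC2 | intermediate
14 | cis-fused 2,2-dimethyl-1-oxa-2-silacyclopentane: Si bonded to tetralin C2 on the face of the side chain, O on the carbinol carbon, other stereocentres as in 12 | COc1cc2c(cc1OC)[C@@H]3[C@H](/C=C/c4ccc(O[Si](C)(C)C(C)(C)C)cc4)O[Si](C)(C)[C@@H]3CC2 | intermediate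
15 | (1S,2R)-1-[(1S,2E)-3-[4-(tert-butyldimethylsilyloxy)phenyl]-1-hydroxyprop-2-en-1-yl]-6,7-dimethoxy-1,2,3,4-tetrahydronaphthalen-2-ol | COc1cc2c(cc1OC)[C@H]([C@@H](O)/C=C/c1ccc(O[Si](C)(C)C(C)(C)C)cc1)[C@H](O)CC2 | intermediate
16 | (1S,2R)-1-[(1S,2E)-1-hydroxy-3-(4-hydroxyphenyl)prop-2-en-1-yl]-6,7-dimethoxy-1,2,3,4-tetrahydronaphthalen-2-ol | COc1cc2c(cc1OC)[C@H]([C@@H](O)/C=C/c1ccc(O)cc1)[C@H](O)CC2 | target

**Step count**
Total: 7 steps. Longest linear sequence: 5 steps (1, 2, 3, 6, 7).

**Steps most likely to fail, with fallbacks**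

Step 6. The risks are over-oxidation of 7 or 12 to the naphthalene, C–C bond formation at C3 instead of C1, and erosion of selectivity with an enal partner. The fallback generates the same allyl radical reductively instead of by C–H oxidation. It sets out from 7: deprotonation with n-BuLi/TMEDA (THF, −78 °C) and a CO2 quench give racemic 6,7-dimethoxy-1,4-dihydronaphthalene-1-carboxylic acid F1. N-Hydroxyphthalimide and diisopropylcarbodiimide convert it into the redox-active ester 1,3-dioxoisoindolin-2-yl 6,7-dimethoxy-1,4-dihydronaphthalene-1-carboxylate F2. Reductive decarboxylation of F2 (4CzIPN, Hantzsch ester, blue LEDs) in the presence of 11 and the same CrCl2/bis(oxazoline) catalyst forms the allylchromium species with no oxidant present. The fallback comes back to the route at 12.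

Step 7. The risk is that the silane, which is allylic to the styrene as well as homoallylic to the ring alkene, adds to the wrong double bond, or that platinum isomerises the ring alkene. The fallback carries the styrene through as an alkyne, which has no feasible intramolecular syn-addition pathway within a five-membered ring. It sets out from 9: Sonogashira coupling with propargyl alcohol (PdCl2(PPh3)2, CuI, Et3N) gives 3-[4-(tert-butyldimethylsilyloxy)phenyl]prop-2-yn-1-ol F3, and MnO2 gives 3-[4-(tert-butyldimethylsilyloxy)phenyl]prop-2-ynal F4. Under the step 6 conditions with 7 this gives (1R)-3-[4-(tert-butyldimethylsilyloxy)phenyl]-1-[(1R)-6,7-dimethoxy-1,4-dihydronaphthalen-1-yl]prop-2-yn-1-ol F5 (same spatial arrangement as 12). The silylation and platinum steps of step 7 then give the O-dimethylsilyl ether of F5 F6 and the alkynyl analogue of oxasilolane 14 F7. KF/KHCO3/H2O2 gives (1S,2R)-1-[(1R)-3-[4-(tert-butyldimethylsilyloxy)phenyl]-1-hydroxyprop-2-yn-1-yl]-6,7-dimethoxy-1,2,3,4-tetrahydronaphthalen-2-ol F8. Trans-hydroalumination of the propargylic alkoxide with NaAlH2(OCH2CH2OMe)2 (THF, 0 °C) gives the E-allylic alcohol, and the fallback comes back to the route at 15, which is desilylated with TBAF as in step 7.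

Step 3. The risks are that n-BuLi starts butadiene polymerisation and that the aryne gives [2+2] or ene products with an acyclic diene. The fallback builds ring B by metathesis instead of cycloaddition. It sets out from 3: double Suzuki–Miyaura allylation with potassium allyltrifluoroborate (PdCl2(dppf), Cs2CO3, THF/H2O, 80 °C) gives 1,2-dimethoxy-4,5-di(prop-2-en-1-yl)benzene F9. Ring-closing metathesis with second-generation Grubbs catalyst (CH2Cl2, 40 °C) closes the ring, and the fallback comes back to the route at 7.

**Further compounds**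
F1 | step 6 | 6,7-dimethoxy-1,4-dihydronaphthalene-1-carboxylic acid (racemic) | COc1cc2c(cc1OC)C(C(=O)O)C=CC2
F2 | step 6 | 1,3-dioxoisoindolin-2-yl 6,7-dimethoxy-1,4-dihydronaphthalene-1-carboxylate (racemic) | COc1cc2c(cc1OC)C(C(=O)ON3C(=O)c4ccccc4C3=O)C=CC2
F3 | step 7 | 3-[4-(tert-butyldimethylsilyloxy)phenyl]prop-2-yn-1-ol | OCC#Cc1ccc(O[Si](C)(C)C(C)(C)C)cc1
F4 | step 7 | 3-[4-(tert-butyldimethylsilyloxy)phenyl]prop-2-ynal | O=CC#Cc1ccc(O[Si](C)(C)C(C)(C)C)cc1
F5 | step 7 | (1R)-3-[4-(tert-butyldimethylsilyloxy)phenyl]-1-[(1R)-6,7-dimethoxy-1,4-dihydronaphthalen-1-yl]prop-2-yn-1-ol | COc1cc2c(cc1OC)[C@H]([C@@H](O)C#Cc1ccc(O[Si](C)(C)C(C)(C)C)cc1)C=CC2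
F6 | step 7 | O-dimethylsilyl (Si–H) ether of F5 | COc1cc2c(cc1OC)[C@H]([C@@H](O[SiH](C)C)C#Cc1ccc(O[Si](C)(C)C(C)(C)C)cc1)C=CC2
F7 | step 7 | alkynyl analogue of oxasilolane 14 (cis-fused, Si on tetralin C2) | COc1cc2c(cc1OC)[C@@H]3[C@H](C#Cc4ccc(O[Si](C)(C)C(C)(C)C)cc4)O[Si](C)(C)[C@@H]3CC2
F8 | step 7 | (1S,2R)-1-[(1R)-3-[4-(tert-butyldimethylsilyloxy)phenyl]-1-hydroxyprop-2-yn-1-yl]-6,7-dimethoxy-1,2,3,4-tetrahydronaphthalen-2-ol | COc1cc2c(cc1OC)[C@H]([C@@H](O)C#Cc1ccc(O[Si](C)(C)C(C)(C)C)cc1)[C@H](O)CC2
F9 | step 3 | 1,2-dimethoxy-4,5-di(prop-2-en-1-yl)benzene | COc1cc(CC=C)c(CC=C)cc1OC
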